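**Strategy**

Ring B (the phenol ring) is not coupled to ring A (the anisole ring) but grown on the ether oxygen. Numbering ring B from the ether carbon C1' (C2' Br, C3' H, C4' Br, C5' Br, C6' OH), the run C3'–C6' carries the H, Br, Br, O pattern of mucobromic acid and enters as 4,5-dibromopyridazin-3-yl triflate, while C1'–C2' enters as the bromoethynyl ether of 3,5-dibromo-2-methoxyphenol. One inverse-demand Diels–Alder reaction with loss of N2 forms C1'–C6' and C2'–C3', closes ring B in its aromatic state and sets all six of its substituents; cleavage of the triflate then frees the C6' phenol.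

Key step: step 8

Remark: mucobromic acid is drawn as the open (Z)-aldehyde acid although it rests mainly as the cyclic 5-hydroxyfuranone, and hydrazine is used as its monohydrate; neither changes the atoms delivered to ring B.

**Route**

Step 1
Reactants: 1 3,5-dibromosalicylaldehyde
Product: 2 3,5-dibromo-2-methoxybenzaldehyde
Conditions: MeI (1.5 equiv), K2CO3 (2 equiv), DMF, 25 °C
Reagents that add atoms: iodomethane, CI
Why: Williamson O-methylation of an acidic, hydrogen-bonded phenol by SN2 attack of the phenoxide on iodomethane, with the aldehyde and both aryl bromides inert.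

Step 2
Reactants: 2 3,5-dibromo-2-methoxybenzaldehyde
Product: 4 3,5-dibromo-2-methoxyphenol, via aryl formate 3 (not isolated)
Conditions: mCPBA (1.5 equiv), CH2Cl2, 40 °C; then K2CO3 (cat.), MeOH, 25 °C; aq. Na2S2O3, then dilute HCl
Reagents that add atoms: 3-chloroperoxybenzoic acid (mCPBA), OOC(=O)c1cccc(Cl)c1
Why: Baeyer–Villiger oxidation in which the ortho-methoxy group favours aryl over hydride migration should give the formate, which base-catalysed methanolysis opens to the phenol.

Step 3
Reactants: 4 3,5-dibromo-2-methoxyphenol; 5 2,4,6-trivinylcyclotriboroxane–pyridine complex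
Product: 6 1,5-dibromo-3-(ethenyloxy)-2-methoxybenzene
Conditions: Cu(OAc)2 (2 equiv), pyridine (10 equiv), 4 Å MS, CH2Cl2, 25 °C, dry air
Reagents that add atoms: none
Why: Chan–Lam oxidative O-vinylation mediated by divalent copper runs at room temperature and leaves aryl bromides untouched.

Step 4
Reactants: 6 1,5-dibromo-3-(ethenyloxy)-2-methoxybenzene
Product: 8 1,5-dibromo-3-{[(Z)-2-bromoethenyl]oxy}-2-methoxybenzene, via dibromoethyl ether 7 (not isolated)
Conditions: Br2 (1.05 equiv), CH2Cl2, −78 °C; then i-Pr2NEt (2.5 equiv), −78 → 40 °C
Reagents that add atoms: bromine, BrBr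
Why: Electrophilic addition of bromine to the enol ether double bond (far more reactive than the dibrominated ring) followed by amine-induced dehydrobromination of the labile α-bromo ether is the classical entry to β-bromovinyl ethers.

Step 5
Reactants: 8 1,5-dibromo-3-{[(Z)-2-bromoethenyl]oxy}-2-methoxybenzene
Product: 11 1,5-dibromo-3-[(bromoethynyl)oxy]-2-methoxybenzene, via ethynyl ether 9 (not isolated), via potassium acetylide 10 (not isolated)
Conditions: KN(SiMe3)2 (2.3 equiv), THF, −78 → −30 °C; then NBS (1.3 equiv), −78 → 0 °C; cold aq. NaHCO3; product kept cold and dark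
Reagents that add atoms: N-bromosuccinimide (NBS), O=C1CCC(=O)N1Br
Why: Anti E2 loss of HBr gives the ethynyl ether, a second equivalent of amide deprotonates it and the acetylide is brominated at carbon by NBS (dehydrohalogenation, then electrophilic halogenation of a metal acetylide), while the silylamide is too weak to metalate the ring C–H between the bromines and cannot undergo bromine–metal exchange.

Step 6
Reactants: 12 mucobromic acid; 13 hydrazine (as monohydrate)
Product: 14 4,5-dibromopyridazin-3(2H)-one
Conditions: 2 M aq. HCl, 0 → 100 °C
Reagents that add atoms: none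
Why: Cyclocondensation of the 1,4-dicarbonyl unit with hydrazine (one nitrogen condenses with the aldehyde carbon, the other is acylated by the carboxyl) is the classical pyridazinone synthesis, and the acidic medium keeps hydrazine from displacing a bromine.

Step 7
Reactants: 14 4,5-dibromopyridazin-3(2H)-one
Product: 15 4,5-dibromopyridazin-3-yl trifluoromethanesulfonate
Conditions: Tf2O (1.2 equiv), 2,6-lutidine (1.5 equiv), CH2Cl2, −40 → 0 °C
Reagents that add atoms: trifluoromethanesulfonic anhydride, O=S(=O)(OS(=O)(=O)C(F)(F)F)C(F)(F)F
Why: O-sulfonylation of the lactam gives the aromatic heteroaryl triflate as is usual for pyridazin-3(2H)-ones, and the hindered base avoids attack on the activated ring.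

Step 8
Reactants: 15 4,5-dibromopyridazin-3-yl trifluoromethanesulfonate; 11 1,5-dibromo-3-[(bromoethynyl)oxy]-2-methoxybenzene
Product: 17 2,3,5-tribromo-6-(3,5-dibromo-2-methoxyphenoxy)phenyl trifluoromethanesulfonate, via diazabicyclooctatriene 16 (not isolated)
Conditions: 15 (2 equiv), slow addition of 11, 2,6-di-tert-butyl-4-methylpyridine (0.1 equiv), BHT (5 mol%), PhCl, sealed tube, 130 °C, −N2
Reagents that add atoms: none
Why: Proposed new method: the oxygen lone pair of 11 raises its HOMO and makes the bromine-bearing alkyne carbon nucleophilic, while two bromines and the sulfonate lower the LUMO of diazine 15, so an inverse-electron-demand [4+2] cycloaddition across pyridazine C3 and C6 should give bicycle 16, which aromatises at once by retro-[4+2] loss of N2, no elimination being needed because the dienophile is an alkyne. The closest known reaction type is the inverse-demand Diels–Alder reaction of acceptor-substituted pyridazines (4,5-dicyano, 3,6-diester) and phthalazines with ynamines, enol ethers and alkynes followed by N2 extrusion; a dibromo sulfonyloxy pyridazine and a haloynol ether have not been shown to be reactive enough, which is the open point. Ring B, the only ring closed, is formed by an intermolecular [4+2] cycloaddition that makes C1'–C6' and C2'–C3' in one event, not by cyclisation of a chain. No stereocentre remains, since both bridgehead centres of 16 become aromatic carbons. The step needs one orientation, nucleophilic alkyne carbon to pyridazine C6; the polarisation of the ynol ether and the fact that C6 is the only unsubstituted, least hindered diene terminus should secure it, and bonding there leaves the developing negative charge on N1 and C3, where the sulfonyloxy oxygen and the adjacent bromine stabilise it. Slow addition of 11 to an excess of 15 with a hindered base and BHT is meant to keep the ynol ether from polymerising or being hydrated before it is trapped.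

Step 9
Reactants: 17 2,3,5-tribromo-6-(3,5-dibromo-2-methoxyphenoxy)phenyl trifluoromethanesulfonate
Product: 18 2,3,5-tribromo-6-(3,5-dibromo-2-methoxyphenoxy)phenol
Conditions: Et4NOH (35% aq., 3 equiv), 1,4-dioxane, 25 °C; then 1 M HCl
Reagents that add atoms: none
Why: Hydroxide attacks the sulfonyl sulfur and expels the electron-poor phenoxide (S–O cleavage of an aryl triflate), a mild hydrolysis that should leave the aryl bromides, the diaryl ether and the methyl ether alone.

**Compound list**

1 | 3,5-dibromosalicylaldehyde (3,5-dibromo-2-hydroxybenzaldehyde) | O=Cc1cc(Br)cc(Br)c1O | starting material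
2 | 3,5-dibromo-2-methoxybenzaldehyde | COc1c(Br)cc(Br)cc1C=O | intermediate
3 | 3,5-dibromo-2-methoxyphenyl formate (not isolated) | COc1c(Br)cc(Br)cc1OC=O | intermediate
4 | 3,5-dibromo-2-methoxyphenol | COc1c(Br)cc(Br)cc1O | intermediate
5 | 2,4,6-trivinylcyclotriboroxane–pyridine complex | C=CB1OB(C=C)OB(C=C)O1.c1ccncc1 | starting material
6 | 1,5-dibromo-3-(ethenyloxy)-2-methoxybenzene | COc1c(Br)cc(Br)cc1OC=C | intermediate
7 | 1,5-dibromo-3-(1,2-dibromoethoxy)-2-methoxybenzene (racemic, not isolated) | COc1c(Br)cc(Br)cc1OC(Br)CBr | intermediate
8 | 1,5-dibromo-3-{[(Z)-2-bromoethenyl]oxy}-2-methoxybenzene | COc1c(Br)cc(Br)cc1O/C=C\Br | intermediate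
9 | 1,5-dibromo-3-(ethynyloxy)-2-methoxybenzene (not isolated) | COc1c(Br)cc(Br)cc1OC#C | intermediate
10 | potassium [(3,5-dibromo-2-methoxyphenoxy)ethynide] (not isolated) | COc1c(Br)cc(Br)cc1OC#[C-].[K+] | intermediate
11 | 1,5-dibromo-3-[(bromoethynyl)oxy]-2-methoxybenzene | COc1c(Br)cc(Br)cc1OC#CBr | intermediate
12 | mucobromic acid ((Z)-2,3-dibromo-4-oxobut-2-enoic acid) | O=C/C(Br)=C(/Br)C(=O)O | starting material
13 | hydrazine (used as monohydrate) | NN | starting material
14 | 4,5-dibromopyridazin-3(2H)-one | O=c1[nH]ncc(Br)c1Br | intermediate
15 | 4,5-dibromopyridazin-3-yl trifluoromethanesulfonate | FC(F)(F)S(=O)(=O)Oc1nncc(Br)c1Br | intermediate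
16 | 5,6,8-tribromo-7-(3,5-dibromo-2-methoxyphenoxy)-2,3-diazabicyclo[2.2.2]octa-2,5,7-trien-1-yl trifluoromethanesulfonate (racemic, not isolated) | FC(F)(F)S(=O)(=O)OC12N=NC(C(Br)=C1Br)C(Br)=C2Oc1cc(Br)cc(Br)c1OC | intermediate
17 | 2,3,5-tribromo-6-(3,5-dibromo-2-methoxyphenoxy)phenyl trifluoromethanesulfonate | COc1c(Br)cc(Br)cc1Oc1c(Br)cc(Br)c(Br)c1OS(=O)(=O)C(F)(F)F | intermediate
18 | 2,3,5-tribromo-6-(3,5-dibromo-2-methoxyphenoxy)phenol | COc1c(Br)cc(Br)cc1Oc1c(Br)cc(Br)c(Br)c1O | target

**Step count**

Total: 9 steps. Longest linear sequence: 7 steps (steps 1, 2, 3, 4, 5, 8, 9); steps 6 and 7 form the second branch.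

**Steps most likely to fail**

1. Step 8 (Proposed new method). The cycloaddition may be too slow at temperatures the ynol ether tolerates, so that polymerisation or hydration of the alkyne, or ipso substitution at the sulfonate-bearing carbon, outruns ring formation; bonding could also start at the wrong diene terminus and give the reversed orientation. The fallback uses known chemistry, sets out from 4 and returns to the route at 18, leaving out 11, 15 and 17. Phenol 4 is arylated with commercial 3,5-dibromo-2-fluorobenzaldehyde by nucleophilic aromatic substitution (K2CO3, DMAc, 90 °C), the ortho formyl group activating the fluoride, to give 3,5-dibromo-2-(3,5-dibromo-2-methoxyphenoxy)benzaldehyde F1. Baeyer–Villiger oxidation (mCPBA, CH2Cl2) should give 3,5-dibromo-2-(3,5-dibromo-2-methoxyphenoxy)phenyl formate F2, which methanolysis (K2CO3, MeOH) converts to 3,5-dibromo-2-(3,5-dibromo-2-methoxyphenoxy)phenol F3. Amine-directed ortho bromination (Br2, t-BuNH2, toluene, −78 °C) should then brominate C5', the only free position ortho to the hydroxyl, because the para position C3' is flanked by two bromines, and give 18.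

2. Step 5. The elimination may stall, the amide base may add to the electron-poor ynol ether, or the acetylide may be brominated incompletely, and the product may decompose during isolation. The fallback avoids both the terminal alkyne and the acetylide; it sets out from 8 and returns at 11. Bromine is added to 8 (Br2, CH2Cl2, −78 °C) to give 1,5-dibromo-2-methoxy-3-(1,2,2-tribromoethoxy)benzene F4, which i-Pr2NEt dehydrobrominates in the same flask to 1,5-dibromo-3-[(2,2-dibromoethenyl)oxy]-2-methoxybenzene F5. A single E2 elimination of HBr from this 1,1-dibromoalkene (KOtBu, 1.1 equiv, THF, −40 °C), the standard route to 1-bromoalkynes, should give 11.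

3. Step 3. Transmetalation to copper may be slow with a hindered, acidic ortho-methoxyphenol, so that protodeboronation and oxidative side reactions of the vinylboron reagent consume it first. The fallback replaces the oxidative coupling by alkylation and elimination; it sets out from 4 and returns at 6. Williamson alkylation of 4 with excess 1,2-dibromoethane (K2CO3, DMF, 60 °C) gives 1,5-dibromo-3-(2-bromoethoxy)-2-methoxybenzene F6, and E2 elimination (KOtBu, THF, 0 °C) should give vinyl ether 6.

**Further compounds**

F1 | step 8 | 3,5-dibromo-2-(3,5-dibromo-2-methoxyphenoxy)benzaldehyde | COc1c(Br)cc(Br)cc1Oc1c(Br)cc(Br)cc1C=O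
F2 | step 8 | 3,5-dibromo-2-(3,5-dibromo-2-methoxyphenoxy)phenyl formate | COc1c(Br)cc(Br)cc1Oc1c(Br)cc(Br)cc1OC=O
F3 | step 8 | 3,5-dibromo-2-(3,5-dibromo-2-methoxyphenoxy)phenol | COc1c(Br)cc(Br)cc1Oc1c(Br)cc(Br)cc1O
F4 | step 5 | 1,5-dibromo-2-methoxy-3-(1,2,2-tribromoethoxy)benzene (racemic) | COc1c(Br)cc(Br)cc1OC(Br)C(Br)Br
F5 | step 5 | 1,5-dibromo-3-[(2,2-dibromoethenyl)oxy]-2-methoxybenzene | COc1c(Br)cc(Br)cc1OC=C(Br)Br
F6 | step 3 | 1,5-dibromo-3-(2-bromoethoxy)-2-methoxybenzene | COc1c(Br)cc(Br)cc1OCCBr
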